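**Retrosynthetic overview**
- Final operations: phenol unmasking and ring-closing metathesis (C8=C9); the seven-membered ring is closed last, on a cis-1,2-disubstituted cyclopentane carrying both esterified carbinols.
- C10 carbinol: catalyst-controlled transfer hydrogenation of an ynone made by acetylide opening of a cis-fused bicyclic γ-lactone (C10 = lactone carbonyl, C6–O = ring oxygen).
- Key bond C6–C7: intermolecular reagent-controlled carbonyl methallylation of a cis aldehyde ester with a methallyl fragment, then lactonisation.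
- Aldehyde ester: from a cis-fused lactone acetal built on a menthyloxy butenolide by conjugate addition, two enolate alkylations (quaternary C1), RCM (the five-membered carbocycle, formed first) and Mukaiyama hydration (C4).
- Chirality source: furfural plus (+)-menthol; ring order auxiliary lactone, then cyclopentene, then cycloheptene.

Assumption: the SMILES is read as the cis-fused isomer (1R,4S,5S,6R,10S) in daucane numbering, i.e. (3S,3aS,4R,8S,8aR) in azulene numbering: angular methyl, H-5 and 4-OH on one face; isopropyl, 6-O and 10-O on the other. Labels C1–C10 below mean: C1 quaternary methyl carbon, C2/C3 ring CH2, C4 carbinol carbon with isopropyl, C5 ring-fusion CH, C6 aroyloxy carbon, C7 CH2, C8=C9 alkene, C10 isovaleryloxy carbon. "Menthyl" means 5-methyl-2-(propan-2-yl)cyclohexyl.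

**Route**

Step 1
Reactants: 1 furfural
Product: 3 5-hydroxyfuran-2(5H)-one (racemic), via furfural endoperoxide 2 (not isolated)
Conditions: O2, hν (visible), methylene blue (cat.), MeOH, rt
Reagents that add atoms: oxygen, O=O
Why: Singlet-oxygen [4+2] cycloaddition to the furan gives the endoperoxide, which methanol fragments to the hydroxybutenolide with loss of the formyl carbon; no lasting stereocentre is set.

Step 2
Reactants: 3 5-hydroxyfuran-2(5H)-one; 4 (+)-menthol
Product: 5 (5S)-5-[(1S,2R,5S)-menthyloxy]furan-2(5H)-one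
Conditions: TsOH (cat.), toluene, reflux (Dean–Stark); crystallise from hexane, re-equilibrate mother liquor with TsOH
Reagents that add atoms: none
Why: Acid-catalysed acetalisation in which the two acetal epimers equilibrate and the (5S)-epimer (mirror image of the familiar (5R)-l-menthyloxy compound) crystallises, a crystallisation-induced diastereomer transformation.

Step 3
Reactants: 5 (5S)-5-[(1S,2R,5S)-menthyloxy]furan-2(5H)-one; 6 2-bromo-3-methylbut-1-ene
Product: 8 (4R,5S)-5-[(1S,2R,5S)-menthyloxy]-4-(3-methylbut-1-en-2-yl)oxolan-2-one, via alkenylmagnesium bromide 7 (not isolated)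
Conditions: 6, Mg, THF, 50 °C; then CuBr·SMe2 (10 mol %), 5, THF, −78 → −30 °C; aq NH4Cl
Reagents that add atoms: none
Why: Copper-catalysed conjugate (1,4-) addition of the alkenyl Grignard reagent; it enters anti to the menthyloxy group, fixing the future ring-fusion carbon C5.

Step 4
Reactants: 8 (4R,5S)-5-[(1S,2R,5S)-menthyloxy]-4-(3-methylbut-1-en-2-yl)oxolan-2-one
Product: 10 (3S,4R,5S)-3-allyl-5-[(1S,2R,5S)-menthyloxy]-4-(3-methylbut-1-en-2-yl)oxolan-2-one, via lithium lactone enolate 9 (not isolated)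
Conditions: LDA, THF, −78 °C; allyl bromide, DMPU, −78 → −40 °C
Reagents that add atoms: allyl bromide (3-bromoprop-1-ene), C=CCBr
Why: Lactone enolate alkylation; the electrophile approaches anti to the neighbouring alkenyl group (this centre is re-set in step 5).

Step 5
Reactants: 10 (3S,4R,5S)-3-allyl-5-[(1S,2R,5S)-menthyloxy]-4-(3-methylbut-1-en-2-yl)oxolan-2-one
Product: 12 (3R,4S,5S)-3-allyl-3-methyl-5-[(1S,2R,5S)-menthyloxy]-4-(3-methylbut-1-en-2-yl)oxolan-2-one, via lithium allyl-lactone enolate 11 (not isolated)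
Conditions: LDA, THF, −78 °C; MeI, DMPU, −78 → −20 °C
Reagents that add atoms: iodomethane, CI
Why: Second enolate alkylation creates quaternary C1; MeI again enters anti to the alkenyl group, so methyl ends trans and allyl cis to it, as ring closure requires.

Step 6
Reactants: 12 (3R,4S,5S)-3-allyl-3-methyl-5-[(1S,2R,5S)-menthyloxy]-4-(3-methylbut-1-en-2-yl)oxolan-2-one
Product: 13 (3S,3aS,6aR)-6a-methyl-3-[(1S,2R,5S)-menthyloxy]-4-(propan-2-yl)-3,3a,6,6a-tetrahydro-1H-cyclopenta[c]furan-1-one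
Conditions: second-generation Grubbs catalyst (5 mol %), toluene, 80 °C
Reagents that add atoms: none
Why: Ring-closing olefin metathesis joins the cis-disposed allyl and 1,1-disubstituted alkenyl groups into the cis-fused cyclopentene, driven by loss of ethylene; no new stereocentre.

Step 7
Reactants: 13 (3S,3aS,6aR)-6a-methyl-3-[(1S,2R,5S)-menthyloxy]-4-(propan-2-yl)-3,3a,6,6a-tetrahydro-1H-cyclopenta[c]furan-1-one
Product: 14 (3S,3aR,4S,6aR)-4-hydroxy-6a-methyl-3-[(1S,2R,5S)-menthyloxy]-4-(propan-2-yl)hexahydro-1H-cyclopenta[c]furan-1-one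
Conditions: Co(acac)2 (20 mol %), PhSiH3, O2 (1 atm), THF, rt
Reagents that add atoms: oxygen, O=O
Why: Mukaiyama (hydrogen-atom-transfer, Markovnikov) hydration; the tertiary C4 radical is trapped by O2 on the convex face of the cis-fused bicycle, so the hydroxyl ends cis to the angular methyl and ring-fusion hydrogen.

Step 8
Reactants: 14 (3S,3aR,4S,6aR)-4-hydroxy-6a-methyl-3-[(1S,2R,5S)-menthyloxy]-4-(propan-2-yl)hexahydro-1H-cyclopenta[c]furan-1-one
Product: 15 (3aR,4S,6aR)-3,4-dihydroxy-6a-methyl-4-(propan-2-yl)hexahydro-1H-cyclopenta[c]furan-1-one (lactol; both C3 epimers)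
Conditions: 1 M HCl, THF, 45 °C
Reagents that add atoms: water, O
Why: Acid hydrolysis of the acylal-type acetal removes the auxiliary; the aldehyde stays masked as the cis-fused lactol (pseudo-acid), which protects the epimerisable C5 centre.

Step 9
Reactants: 15 (3aR,4S,6aR)-3,4-dihydroxy-6a-methyl-4-(propan-2-yl)hexahydro-1H-cyclopenta[c]furan-1-one
Product: 16 methyl (1R,2R,3S)-2-formyl-3-hydroxy-1-methyl-3-(propan-2-yl)cyclopentane-1-carboxylate
Conditions: TMSCHN2, MeOH/toluene (1:4), 0 °C; used at once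
Reagents that add atoms: (trimethylsilyl)diazomethane, C[Si](C)(C)C=[N+]=[N-]
Why: Diazoalkane esterification traps the ring-opened acid tautomer under neutral conditions, releasing the cis aldehyde without epimerisation.

Step 10
Reactants: 16 methyl (1R,2R,3S)-2-formyl-3-hydroxy-1-methyl-3-(propan-2-yl)cyclopentane-1-carboxylate; 17 (2-methylprop-2-en-1-yl)magnesium chloride
Product: 20 (3R,3aS,4S,6aR)-4-hydroxy-6a-methyl-3-(2-methylprop-2-en-1-yl)-4-(propan-2-yl)hexahydro-1H-cyclopenta[c]furan-1-one, via methallyldiisopinocampheylborane 18 (not isolated), via hydroxy methyl ester 19 (not isolated)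
Conditions: 17 and (+)-Ipc2BOMe [from (−)-α-pinene] (2.5 equiv each), Et2O, −78 °C → rt; then 16, −78 °C; 3 M NaOH, 30% H2O2, rt; TsOH (cat.), CH2Cl2, rt
Reagents that add atoms: none
Why: Brown asymmetric allylboration (carbonyl allylation through a chair Zimmerman–Traxler transition state); this reagent adds methallyl to the Re face, giving the (R)-carbinol at C6 under reagent control, and the cis γ-hydroxy ester lactonises.

Step 11
Reactants: 20 (3R,3aS,4S,6aR)-4-hydroxy-6a-methyl-3-(2-methylprop-2-en-1-yl)-4-(propan-2-yl)hexahydro-1H-cyclopenta[c]furan-1-one; 21 ethynyl(trimethyl)silane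
Product: 23 1-{(1R,2S,3S)-3-hydroxy-2-[(1R)-1-hydroxy-3-methylbut-3-en-1-yl]-1-methyl-3-(propan-2-yl)cyclopentyl}-3-(trimethylsilyl)prop-2-yn-1-one, via lithium trimethylsilylacetylide 22 (not isolated)
Conditions: 21 (3.5 equiv), n-BuLi (3.3 equiv), THF, −78 °C; then 20, −78 → −30 °C; aq NH4Cl
Reagents that add atoms: none
Why: Acetylide addition to the lactone carbonyl; the tetrahedral lithium hemiketal is stable at low temperature, so one addition occurs and work-up opens it to the ynone and the free C6 carbinol.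

Step 12
Reactants: 23 1-{(1R,2S,3S)-3-hydroxy-2-[(1R)-1-hydroxy-3-methylbut-3-en-1-yl]-1-methyl-3-(propan-2-yl)cyclopentyl}-3-(trimethylsilyl)prop-2-yn-1-one
Product: 24 C6-O-(4-acetoxybenzoyl) ynone (4-acetoxybenzoate of 23 at its secondary hydroxyl)
Conditions: 4-acetoxybenzoyl chloride, pyridine, DMAP (cat.), CH2Cl2, 0 °C → rt
Reagents that add atoms: 4-acetoxybenzoyl chloride, CC(=O)Oc1ccc(cc1)C(Cl)=O
Why: DMAP-catalysed O-acylation of the only secondary hydroxyl; the tertiary C4 alcohol is too hindered to react.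

Step 13
Reactants: 24 C6-O-(4-acetoxybenzoyl) ynone
Product: 25 (10R)-propargylic alcohol (C10 ketone of 24 reduced; same spatial sense as 10S in the target)
Conditions: RuCl(p-cymene)[(R,R)-TsDPEN] (5 mol %), i-PrOH, rt
Reagents that add atoms: none
Why: Noyori asymmetric transfer hydrogenation; the (R,R)-catalyst delivers hydride to one ynone face (alkynyl recognised by CH/π interaction), reinforced by Felkin–Anh approach anti to the C1–C5 bond, setting C10.

Step 14
Reactants: 25 (10R)-propargylic alcohol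
Product: 26 C10-O-(3-methylbutanoyl) ester of 25
Conditions: 3-methylbutanoyl chloride, pyridine, DMAP, CH2Cl2, rt
Reagents that add atoms: 3-methylbutanoyl chloride, CC(C)CC(Cl)=O
Why: DMAP-catalysed acylation of the secondary propargylic alcohol; the tertiary alcohol stays free.

Step 15
Reactants: 26 C10-O-(3-methylbutanoyl) ester
Product: 27 terminal alkyne (C-desilylated 26; 10S)
Conditions: TBAF, AcOH (1:1), THF, 0 °C
Reagents that add atoms: none
Why: Fluoride-induced protodesilylation of the alkynylsilane; acetic acid buffering spares the aryl acetate and the other esters.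

Step 16
Reactants: 27 terminal alkyne
Product: 28 diene (alkyne of 27 reduced to CH=CH2; 1R,4S,5S,6R,10S)
Conditions: H2 (1 atm), Pd/CaCO3 poisoned with Pb(OAc)2, quinoline, EtOAc, rt
Reagents that add atoms: none
Why: Lindlar semi-hydrogenation stops at the alkene and leaves the 1,1-disubstituted alkene untouched.

Step 17
Reactants: 28 diene
Product: 29 (3S,3aS,4R,8S,8aR)-3-hydroxy-6,8a-dimethyl-8-[(3-methylbutanoyl)oxy]-3-(propan-2-yl)-1,2,3,3a,4,5,8,8a-octahydroazulen-4-yl 4-acetoxybenzoate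
Conditions: second-generation Grubbs catalyst (10 mol %), toluene (2 mM), 80 °C
Reagents that add atoms: none
Why: Ring-closing metathesis of the vinyl and 1,1-disubstituted alkenes, held cis on the cyclopentane, closes the seven-membered ring with the trisubstituted C8=C9 alkene; no stereocentre is touched.

Step 18
Reactants: 29 (3S,3aS,4R,8S,8aR)-3-hydroxy-6,8a-dimethyl-8-[(3-methylbutanoyl)oxy]-3-(propan-2-yl)-1,2,3,3a,4,5,8,8a-octahydroazulen-4-yl 4-acetoxybenzoate
Product: 30 (3S,3aS,4R,8S,8aR)-3-hydroxy-6,8a-dimethyl-8-[(3-methylbutanoyl)oxy]-3-(propan-2-yl)-1,2,3,3a,4,5,8,8a-octahydroazulen-4-yl 4-hydroxybenzoate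
Conditions: pyrrolidine (3 equiv), CH2Cl2, 0 °C
Reagents that add atoms: none
Why: Chemoselective aminolysis of the aryl acetate, far more electrophilic than the alkyl benzoate and isovalerate esters, frees the phenol.

**Compound list**

1 | furfural (furan-2-carbaldehyde) | O=Cc1ccco1 | starting material
2 | furfural endoperoxide, 2,3,7-trioxabicyclo[2.2.1]hept-5-ene-1-carbaldehyde (racemic) | O=CC12C=CC(OO1)O2 | intermediate
3 | 5-hydroxyfuran-2(5H)-one (racemic) | O=C1C=CC(O)O1 | intermediate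
4 | (+)-menthol, (1S,2R,5S)-5-methyl-2-(propan-2-yl)cyclohexan-1-ol | CC(C)[C@H]1CC[C@H](C)C[C@@H]1O | starting material
5 | (5S)-5-[(1S,2R,5S)-menthyloxy]furan-2(5H)-one | O=C1O[C@H](O[C@H]2C[C@@H](C)CC[C@@H]2C(C)C)C=C1 | intermediate
6 | 2-bromo-3-methylbut-1-ene | C=C(Br)C(C)C | starting material
7 | (3-methylbut-1-en-2-yl)magnesium bromide | C=C([Mg]Br)C(C)C | intermediate
8 | (4R,5S)-5-[(1S,2R,5S)-menthyloxy]-4-(3-methylbut-1-en-2-yl)oxolan-2-one (alkenyl trans to menthyloxy) | O=C1O[C@H](O[C@H]2C[C@@H](C)CC[C@@H]2C(C)C)[C@@H](C(=C)C(C)C)C1 | intermediate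
9 | lithium enolate of 8 | [Li]OC1=C[C@H](C(=C)C(C)C)[C@@H](O[C@H]2C[C@@H](C)CC[C@@H]2C(C)C)O1 | intermediate
10 | (3S,4R,5S)-3-allyl-5-[(1S,2R,5S)-menthyloxy]-4-(3-methylbut-1-en-2-yl)oxolan-2-one (all trans) | O=C1O[C@H](O[C@H]2C[C@@H](C)CC[C@@H]2C(C)C)[C@@H](C(=C)C(C)C)[C@@H]1CC=C | intermediate
11 | lithium enolate of 10 | [Li]OC1=C(CC=C)[C@H](C(=C)C(C)C)[C@@H](O[C@H]2C[C@@H](C)CC[C@@H]2C(C)C)O1 | intermediate
12 | (3R,4S,5S)-3-allyl-3-methyl-5-[(1S,2R,5S)-menthyloxy]-4-(3-methylbut-1-en-2-yl)oxolan-2-one (methyl trans, allyl cis to the alkenyl group) | O=C1O[C@H](O[C@H]2C[C@@H](C)CC[C@@H]2C(C)C)[C@@H](C(=C)C(C)C)[C@@]1(C)CC=C | intermediate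
13 | (3S,3aS,6aR)-6a-methyl-3-[(1S,2R,5S)-menthyloxy]-4-(propan-2-yl)-3,3a,6,6a-tetrahydro-1H-cyclopenta[c]furan-1-one (cis-fused) | O=C1O[C@H](O[C@H]3C[C@@H](C)CC[C@@H]3C(C)C)[C@H]2C(C(C)C)=CC[C@@]12C | intermediate
14 | (3S,3aR,4S,6aR)-4-hydroxy-6a-methyl-3-[(1S,2R,5S)-menthyloxy]-4-(propan-2-yl)hexahydro-1H-cyclopenta[c]furan-1-one | O=C1O[C@H](O[C@H]3C[C@@H](C)CC[C@@H]3C(C)C)[C@H]2[C@@](O)(C(C)C)CC[C@@]12C | intermediate
15 | (3aR,4S,6aR)-3,4-dihydroxy-6a-methyl-4-(propan-2-yl)hexahydro-1H-cyclopenta[c]furan-1-one (lactol, both C3 epimers) | O=C1OC(O)[C@H]2[C@@](O)(C(C)C)CC[C@@]12C | intermediate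
16 | methyl (1R,2R,3S)-2-formyl-3-hydroxy-1-methyl-3-(propan-2-yl)cyclopentane-1-carboxylate | COC(=O)[C@]1(C)CC[C@](O)(C(C)C)[C@@H]1C=O | intermediate
17 | (2-methylprop-2-en-1-yl)magnesium chloride | CC(=C)C[Mg]Cl | starting material
18 | B-(2-methylprop-2-en-1-yl)bis[(1S,2R,3S,5S)-isopinocampheyl]borane | CC(=C)CB([C@H]1C[C@H]2C[C@@H]([C@@H]1C)C2(C)C)[C@H]1C[C@H]2C[C@@H]([C@@H]1C)C2(C)C | intermediate
19 | methyl (1R,2S,3S)-3-hydroxy-2-[(1R)-1-hydroxy-3-methylbut-3-en-1-yl]-1-methyl-3-(propan-2-yl)cyclopentane-1-carboxylate | COC(=O)[C@]1(C)CC[C@](O)(C(C)C)[C@@H]1[C@H](O)CC(C)=C | intermediate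
20 | (3R,3aS,4S,6aR)-4-hydroxy-6a-methyl-3-(2-methylprop-2-en-1-yl)-4-(propan-2-yl)hexahydro-1H-cyclopenta[c]furan-1-one | O=C1O[C@H](CC(C)=C)[C@H]2[C@@](O)(C(C)C)CC[C@@]12C | intermediate
21 | ethynyl(trimethyl)silane | C#C[Si](C)(C)C | starting material
22 | lithium (trimethylsilyl)acetylide | [Li]C#C[Si](C)(C)C | intermediate
23 | 1-{(1R,2S,3S)-3-hydroxy-2-[(1R)-1-hydroxy-3-methylbut-3-en-1-yl]-1-methyl-3-(propan-2-yl)cyclopentyl}-3-(trimethylsilyl)prop-2-yn-1-one | C[Si](C)(C)C#CC(=O)[C@]1(C)CC[C@](O)(C(C)C)[C@@H]1[C@H](O)CC(C)=C | intermediate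
24 | 4-acetoxybenzoate of 23 at the secondary (C6) hydroxyl | C[Si](C)(C)C#CC(=O)[C@]1(C)CC[C@](O)(C(C)C)[C@@H]1[C@H](OC(=O)c2ccc(OC(C)=O)cc2)CC(C)=C | intermediate
25 | (10R)-propargylic alcohol from 24 (other centres unchanged) | C[Si](C)(C)C#C[C@H](O)[C@]1(C)CC[C@](O)(C(C)C)[C@@H]1[C@H](OC(=O)c2ccc(OC(C)=O)cc2)CC(C)=C | intermediate
26 | 3-methylbutanoate of 25 at the C10 hydroxyl | C[Si](C)(C)C#C[C@H](OC(=O)CC(C)C)[C@]1(C)CC[C@](O)(C(C)C)[C@@H]1[C@H](OC(=O)c2ccc(OC(C)=O)cc2)CC(C)=C | intermediate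
27 | terminal alkyne from 26 (10S) | C#C[C@H](OC(=O)CC(C)C)[C@]1(C)CC[C@](O)(C(C)C)[C@@H]1[C@H](OC(=O)c2ccc(OC(C)=O)cc2)CC(C)=C | intermediate
28 | diene, vinyl analogue of 27 (1R,4S,5S,6R,10S) | C=C[C@H](OC(=O)CC(C)C)[C@]1(C)CC[C@](O)(C(C)C)[C@@H]1[C@H](OC(=O)c2ccc(OC(C)=O)cc2)CC(C)=C | intermediate
29 | (3S,3aS,4R,8S,8aR)-3-hydroxy-6,8a-dimethyl-8-[(3-methylbutanoyl)oxy]-3-(propan-2-yl)-1,2,3,3a,4,5,8,8a-octahydroazulen-4-yl 4-acetoxybenzoate | CC1=C[C@H](OC(=O)CC(C)C)[C@]2(C)CC[C@](O)(C(C)C)[C@@H]2[C@H](OC(=O)c3ccc(OC(C)=O)cc3)C1 | intermediate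
30 | (3S,3aS,4R,8S,8aR)-3-hydroxy-6,8a-dimethyl-8-[(3-methylbutanoyl)oxy]-3-(propan-2-yl)-1,2,3,3a,4,5,8,8a-octahydroazulen-4-yl 4-hydroxybenzoate (CNP0086724.3) | CC1=C[C@H](OC(=O)CC(C)C)[C@]2(C)CC[C@](O)(C(C)C)[C@@H]2[C@H](OC(=O)c2ccc(O)cc2)C1 | target

**Summary**

Total step count: 18. Longest linear sequence: 18 steps (furfural to 30).

Three steps most likely to fail:

Step 3. A hindered, α-branched alkenyl Grignard must add 1,4 to the alkoxybutenolide; 1,2-addition or reduction may compete. The fallback sets out from 5 and uses an acyl-anion equivalent instead. 2-Lithio-2-(propan-2-yl)-1,3-dithiane (n-BuLi, THF, −78 °C) adds 1,4 and anti to the menthyloxy group to give the dithianyl lactone F1. Unmasking with Hg(ClO4)2 and CaCO3 in aqueous THF gives the isopropyl ketone F2. Takai–Lombardo methylenation (Zn, CH2Br2, TiCl4) converts it into 8, where the route is rejoined.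

Step 8. Aqueous acid next to a tertiary cyclopentanol may cause E1 dehydration, or the acetal may cleave slowly. The fallback sets out from 13 and reverses the order of events. The menthyl acetal is cleaved first (1 M HCl, THF) while C4 is still an alkene carbon, giving the alkene lactol F3. The Co(acac)2/PhSiH3/O2 hydration is then run on it (the lactol keeps the aldehyde masked), which comes back to the route at 15.

Step 11. Single addition of an acetylide to an α-quaternary lactone may be sluggish or over-add. The fallback sets out from 20 and goes through the aldehyde oxidation level. Reduction with i-Bu2AlH at −78 °C gives the lactol F4. Excess lithium (trimethylsilyl)acetylide adds to its hydroxy-aldehyde tautomer to give the propargylic diol F5 as a C10 epimer mixture. MnO2 oxidises only the propargylic hydroxyl, which returns to 23; C10 is then set in step 13 as planned.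

Further compounds
F1 | step 3 | trans-4-[2-(propan-2-yl)-1,3-dithian-2-yl]-5-[(1S,2R,5S)-menthyloxy]oxolan-2-one (same C4/C5 sense as 8) | O=C1O[C@H](O[C@H]2C[C@@H](C)CC[C@@H]2C(C)C)[C@@H](C3(C(C)C)SCCCS3)C1
F2 | step 3 | trans-4-(2-methylpropanoyl)-5-[(1S,2R,5S)-menthyloxy]oxolan-2-one (same C4/C5 sense as 8) | O=C1O[C@H](O[C@H]2C[C@@H](C)CC[C@@H]2C(C)C)[C@@H](C(=O)C(C)C)C1
F3 | step 8 | (3aS,6aR)-3-hydroxy-6a-methyl-4-(propan-2-yl)-3,3a,6,6a-tetrahydro-1H-cyclopenta[c]furan-1-one (lactol, both C3 epimers) | O=C1OC(O)[C@H]2C(C(C)C)=CC[C@@]12C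
F4 | step 11 | (3R,3aS,4S,6aR)-6a-methyl-3-(2-methylprop-2-en-1-yl)-4-(propan-2-yl)hexahydro-1H-cyclopenta[c]furan-1,4-diol (lactol of 20, both C1 epimers) | OC1O[C@H](CC(C)=C)[C@H]2[C@@](O)(C(C)C)CC[C@@]12C
F5 | step 11 | propargylic diol, C10 epimer mixture of the reduced form of 23 | C[Si](C)(C)C#CC(O)[C@]1(C)CC[C@](O)(C(C)C)[C@@H]1[C@H](O)CC(C)=C
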